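Its constants are those of an exercise; no experiment stands behind them.

Capture at the charged level, 0.0240 /min, runs faster than ring closure, 0.0057 /min, and I want to know what that lead is worth over a run.

    capture agent + activated form → trapped intermediate (k1 = 0.32 /M/min)
    starting material + activator → activated form (k2 = 0.044 /M/min)
    starting material + activated form → open dimer (k3 = 0.022 /M/min)
    2 starting material → self-condensation product (k4 = 0.0045 /M/min)
    activated form → ring (k5 = 0.0057 /min)

| setting | alder | ash | oak | larch |
|---|---|---|---|---|
| starting material | 0.25 M | 0.25 M | 0.25 M | 0.25 M (fed, over 2.5 h) |
| activator | 1.50 equiv (fed, over 2.5 h) | 1.50 equiv | 1.50 equiv (in portions, 3, over 2.5 h) | 1.50 equiv |
| capture agent | 0.0750 M | 0.0750 M | 0.0750 M | 0.0750 M |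
| time | 12 h | 12 h | 12 h | 12 h |
| remark | all else is in the flask from the start; the feed brings no volume worth counting | everything together at the start | first portion at the start, last at 2.5 h | all else is in the flask from the start; the feed brings no volume worth counting |

- a species is counted by the starting material in it: one open dimer or self-condensation product counts as two
- for a step with 2 of a species take k times the square, and two of it per event
- run time (alder): 12 h

- the flask that comes out highest in amount of trapped intermediate, in percent of the starting material charged; "all alike" if 1.5 percentage points covers them all (alder / ash / oak / larch / all alike)
- amount of trapped intermediate at the end, in percent of the starting material charged, alder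
- amount of trapped intermediate at the end, in percent of the starting material charged, ash
- amount of trapped intermediate at the end, in percent of the starting material charged, oak
- amount of trapped intermediate at the end, in percent of the starting material charged, larch

Each trapped intermediate costs one capture agent, and the capture agent is charged below the starting material, so it is the limiting reagent. The trapped intermediate therefore stops at 30.0%, and I name this the ceiling: capture agent charged over starting material charged.

In one extreme, the whole starting material turns into activated form at once. I freeze the activated form at 0.25 M, so the capture agent lives 12.5 min against 175 min for the activated form, and the trapped intermediate meets the ceiling.

In the other extreme, activated form trickles in and each bit splits between capture and loss. I freeze the starting material at its charge, which makes the loss strongest, and define the leak L as ring closure plus dimer formation over the capture constant: 0.0350 M. With C the capture agent charged, the fraction of it surviving is about exp(-(M-C)/L) once M of activated form has been made. A pessimistic M is 0.125 M, half the starting material charged; it leaves a fraction 24.0%, and the trapped intermediate reaches about 22.8%.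

The real flasks lie between these, and I expect them above 22.8%, because the activated form made is more than the capture agent charged even at the pessimistic M, with the leak held at the charged starting material.

The forecast gives 29.8% for alder, 29.9% for ash, 29.9% for oak and 30% for larch, verdict all alike, on the ground of “capping the trapped intermediate at 30% of the starting material”.

The simulation gives 29.9% for alder, 30.0% for ash, 29.9% for oak and 30.0% for larch, so the answer is all alike. In oak, 0.47% of the capture agent charge is left at 12.0 h. Multiplied by the ceiling, that residue is worth 0.141% of the starting material charged.

For the neighbour, oak with 0.030 M of capture agent, the ceiling becomes 12.0%. The computed result there is 12.0%.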